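Counting chains was the easy step, so I started there.

| flask | free monomer | initiator | remark | time |
|---|---|---|---|---|
| north | 8.7 mM (fed, over 20 min) | 4.5 mol% | run made earlier |  |
| north-west | 16 mM (fed, over 20 min) | 4.5 mol% | run made earlier |  |
| Sunday's | 20 mM (fed, over 20 min) | 4.5 mol% |  | 25 h |
| Saturday's | 10 mM (fed, over 20 min) | 4.5 mol% |  | 25 h |

- north (time / h: monomer in chains / %, free monomer / %): 4.00: 69, 31; 8.00: 85, 13; 10.0: 89, 13; 15.0: 90, 10; 20.0: 93, 5; 25.0: 91, 10
- north-west (time / h: monomer in chains / %, free monomer / %): 2.00: 56, 41; 3.00: 68, 31; 5.00: 83, 14; 8.00: 90, 7; 10.0: 95, 4; 15.0: 95, 4; 25.0: 96, 5

(readings scatter by 1.5 percentage points)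

- the average divides the monomer in chains by the number of chains, living and dead together; two radicals that join make one chain
- what was read earlier has a scatter of 1.5 percentage points, one standard deviation
- the earlier runs do not show the number of chains; that part of a forecast is a guess

* which of the two ends with the longer chains by the average number of monomer units in a chain (living and dead chains, two that joined counted as one) ("neither" if they lie within 10%) (Sunday's / Saturday's / neither)
* average number of monomer units in a chain (living and dead chains, two that joined counted as one) at the end, Sunday's
* average number of monomer units in a chain (living and dead chains, two that joined counted as one) at the end, Saturday's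

The initiator was charged in the smaller amount, so I wrote its balance. The earlier runs showed no chains, so this part was a guess: I let each initiator end as one chain, which made it the limiting reagent of the count. For Sunday's flask that gave 0.900 mM, and for Saturday's 0.450 mM. I called this the chain count, the initiator charged per starting volume.

Length is monomer in chains over chain count. The loading was the same in both flasks, so the charge cancelled, and each length was the share in chains divided by 4.5 mol%. The opposite outcome therefore needed shares more than 10% apart.

The north run ended with a reading of 0.870 mM free monomer, and the north-west run with 0.800 mM. I took the second for both new flasks. That put 96.0% in chains in Sunday's and 92.0% in Saturday's, so the lengths were 21.3 and 20.4. For Sunday's to count as longer, with its share held at 96.0%, Saturday's free monomer had to stand above 12.7% of its charge, and I had 8.00%.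

The forecast said neither, with 22 for Sunday's and 21 for Saturday's, both above mine: “Some coupling or incomplete initiation would raise both slightly, which is the guessed part.”

The flasks gave neither: 21.6 for Sunday's and 20.7 for Saturday's.

    monomer in chains → over-reaction product (k = 5.65 × 10⁻⁴ /h)
    free monomer + growing radical → monomer in chains + growing radical, rate k2*[growing radical]*[free monomer] (k = 9.38 × 10⁶ /M/h)
    initiator → 2 initiating radical (k = 0.293 /h)
    free monomer + initiating radical → growing radical + monomer in chains (k = 16000 /M/s)
    2 growing radical → dead chain (k = 2.10 × 10⁷ /M/s)

At the end, Sunday's flask held dead chain at 0.899 mM against my count of 0.900 mM, and Saturday's held 0.450 mM against 0.450 mM. Saturday's free monomer stood at 5.88%, less than the 12.7% I had reckoned for the other outcome. The neighbouring flask was Saturday's with 1.8 mol% of initiator. Its chain count was 0.180 mM, and its dead chain stood at 0.180 mM. Its monomer in chains was 80.3% of the charge, so the count gave 44.6. The neighbouring flask itself gave 44.7.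

The data were generated by integration from invented constants; noise was put on by code.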